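How far has the electrophile gone in the new flask after 40 h, and at what pH does that flask stand?

common to all: electrophile 0.050 M

|  | buffer base | buffer acid | solid nucleophile | remark | time |
|---|---|---|---|---|---|
| eta | 0.025 M | 0.0075 M | 0.045 M | run made earlier |  |
| gamma | 0.025 M | 0.011 M | 0.045 M | run made earlier |  |
| flask | 0.0250 M | 0.0150 M | 0.0450 M |  | 40 h |

- eta (time / h: electrophile / %, product / %): 6.00: 100.6, 0; 12.0: 96.2, 0.6; 15.0: 97.2, 4.8; 25.0: 89.5, 11.5; 30.0: 84.1, 14.6; 40.0: 76.4, 24.5
- gamma (time / h: electrophile / %, product / %): 6.00: 101.4, 0; 12.0: 99.3, 0.5; 15.0: 98.9, 3.2; 25.0: 89.4, 9.7; 30.0: 87.7, 12.4; 40.0: 79.1, 20.3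

(readings scatter by 1 percentage point)

- part of the electrophile that has reacted at 40 h
- pH of the solution at 40 h

- the earlier runs were read with a standard deviation of 1 percentage point
- at the start none of the solid nucleophile is in solution
- the earlier runs do not show the pH; that part of a forecast is a guess

We reckon in half-lives. The eta run keeps 76.4% of its electrophile at 40.0 h, which is 0.388 half-lives spent: the number of halvings that takes the electrophile from what was charged to what is left, as if its loss were pseudo-first-order.

Turn the time first. By hand, a steady loss makes the count grow as the clock does, 1.60 times from 25.0 h to 40.0 h. But the eta run reads 0.160 at the earlier reading, so its count grows 2.42 times, faster than the clock. Its product reads just 0.6% at 12.0 h: a lag.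

Now the buffer acid. By hand, a count inverse in buffer acid would drop 1.47 times from the eta run to the gamma run. The gamma run reads 0.338, a drop of 1.15 times, less than that, as far as readings with this scatter show.

A straight line of count against buffer acid through both runs gives the new flask 0.281, so we expect 17.7% reacted. The forecast, by its own route, a power of the acid that it calls “weaker than simple inverse proportionality”, gives 18%, and it guesses a pH of 7.

The new flask gives 19.0% reacted at pH 7.54. Its equations, hidden until now:

    electrophile + nucleophile → acid + product + leaving group (k = 0.700 L mol⁻¹ h⁻¹)
    protonated nucleophile ⇌ nucleophile + acid, settled at all times (K = 1.30 × 10⁻⁸ M)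
    buffer acid ⇌ buffer base + acid, settled at all times (K = 1.60 × 10⁻⁵ M)
    solid nucleophile ⇌ nucleophile, rate k4*(cs4 - [nucleophile]) while solid is left; crystals form when [nucleophile] > cs4 (solubility = 39.0 mM, k = 0.0390 h⁻¹)

That is 0.303 half-lives spent in the new flask, a little above our line's 0.281 and below the gamma run's 0.338. The neighbouring flask is like the new one but charged with 0.12 M of electrophile, which makes the solid nucleophile 0.375 equiv against 0.900 equivalents. A count blind to the charge would read 0.303 there too. The neighbouring flask spends 0.175, which is 0.578 of the new flask's count, and reaches 11.4%. Its nucleophile at 40.0 h stands at 0.00291 M, against 0.0111 M in the new flask.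

All runs stem from a simulated flask for substances that don't exist, and the scatter is random.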